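The seven-membered ring is traced back to a cyclopentane-1,3-dione whose carbons C6–C10 are inserted between C1 and C5 of a cyclopentene. The C2 oxygen, which sits beside the quaternary carbon C1 of the five-membered ring (C1–C5), holds the dione enol over the C1=C5 double bond, so that one irradiation forms C1–C10 and C5–C6, sets C1 syn to that oxygen and closes a 2-oxabicyclo[2.1.1]hexane. Acid then cleaves C6–C10 (retro-aldol), which opens the cage to the cycloheptane-6,9-dione and frees C2–OH. The precursor is the enol ether of 4-methylcyclopentane-1,3-dione with (1S,4R)-4-isopropyl-2-methylcyclopent-2-ene-1,4-diol, bound through the secondary oxygen.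

Key step: step 7

Remark (numbering): daucane numbering is used throughout; the five-membered ring is C1 (quaternary, CH3), C2 (O), C3, C4 (C(OH)iPr), C5, and the seven-membered ring is C1, C5, C6, C7, C8 (CH3), C9, C10; α is the face of the C2 oxygen, β the face of the C1 methyl group.

Remark (assumption): C8 is formed as both epimers in step 6 and is carried as the mixture, because it becomes sp2 in step 15; the SMILES of 9–14, 18 and 19 therefore leave C8 undefined.

Remark (design): the tertiary C4 hydroxyl is left unprotected from 6 to 18, since it is inert in the Mitsunobu step, rides through the alkylation as its lithium alkoxide, is no chromophore, and is needed free for the directed reduction.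

Step 1
Reactants: 1 (R)-4-(tert-butyldimethylsilyloxy)cyclopent-2-en-1-one
Product: 2 (3R,4R)-4-(tert-butyldimethylsilyloxy)-3-methyl-1-(trimethylsilyloxy)cyclopent-1-ene
Conditions: Me2CuLi (CuI, 2 MeLi), TMSCl, Et3N, THF, −78 °C
Reagents that add atoms: lithium dimethylcuprate, [Li+].C[Cu-]C; chlorotrimethylsilane, C[Si](C)(C)Cl
Why: Conjugate addition of the Gilman reagent should occur anti to the silyloxy group, and silylation of the enolate on the carbonyl side as it forms prevents enolate equilibration and β-elimination of the silyloxy group; the methyl-bearing stereocentre is erased in step 2.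

Step 2
Reactants: 2 (3R,4R)-4-(tert-butyldimethylsilyloxy)-3-methyl-1-(trimethylsilyloxy)cyclopent-1-ene
Product: 3 (R)-4-(tert-butyldimethylsilyloxy)-3-methylcyclopent-2-en-1-one
Conditions: Pd(OAc)2 (1.05 equiv), MeCN, rt
Reagents that add atoms: none
Why: Saegusa–Ito oxidation of the regiodefined silyl enol ether should return the enone with the methyl group now on the β-carbon, while the oxygen-bearing stereocentre is not touched.

Step 3
Reactants: 3 (R)-4-(tert-butyldimethylsilyloxy)-3-methylcyclopent-2-en-1-one; 4 isopropylmagnesium chloride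
Product: 5 (1R,4R)-4-(tert-butyldimethylsilyloxy)-3-methyl-1-(propan-2-yl)cyclopent-2-en-1-ol (OH cis to OTBS)
Conditions: CeCl3 (anhydrous), 4, THF, −78 °C; then 3, −78 °C
Reagents that add atoms: none
Why: 1,2-Addition of the weakly basic organocerium reagent should suppress enolisation, reduction and conjugate addition, and attack on the carbonyl face anti to the silyloxy group places isopropyl trans and the new hydroxyl cis to OTBS, which sets C4.

Step 4
Reactants: 5 (1R,4R)-4-(tert-butyldimethylsilyloxy)-3-methyl-1-(propan-2-yl)cyclopent-2-en-1-ol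
Product: 6 (1R,4R)-3-methyl-1-(propan-2-yl)cyclopent-2-ene-1,4-diol (cis-diol)
Conditions: TBAF, THF, 0 °C to rt
Reagents that add atoms: none
Why: Fluoride-mediated desilylation is non-acidic, so the ionisable tertiary allylic alcohol should survive.

Step 5
Reactants: 6 (1R,4R)-3-methyl-1-(propan-2-yl)cyclopent-2-ene-1,4-diol; 7 cyclopentane-1,3-dione
Product: 8 3-{[(1S,4R)-4-hydroxy-2-methyl-4-(propan-2-yl)cyclopent-2-en-1-yl]oxy}cyclopent-2-en-1-one
Conditions: PPh3, DIAD, THF, 0 °C to rt
Reagents that add atoms: none
Why: Mitsunobu reaction, in which the acidic dione is O-alkylated by the oxyphosphonium ion of the secondary allylic alcohol (the tertiary alcohol is inert) in an SN2 displacement that inverts C2, so that the ether oxygen ends trans to the C4 hydroxyl and cis to isopropyl.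

Step 6
Reactants: 8 3-{[(1S,4R)-4-hydroxy-2-methyl-4-(propan-2-yl)cyclopent-2-en-1-yl]oxy}cyclopent-2-en-1-one
Product: 9 3-{[(1S,4R)-4-hydroxy-2-methyl-4-(propan-2-yl)cyclopent-2-en-1-yl]oxy}-5-methylcyclopent-2-en-1-one (both C8 epimers)
Conditions: LDA (2.2 equiv), THF, −78 °C; MeI, DMPU, −78 to −40 °C
Reagents that add atoms: iodomethane, CI
Why: Stork–Danheiser-type alkylation, in which kinetic deprotonation of the 3-alkoxy enone occurs at the α′ carbon (C8) while the second equivalent of base holds the tertiary alcohol as an unreactive lithium alkoxide, so methylation should occur on carbon only; both C8 epimers are acceptable.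

Step 7
Reactants: 9 3-{[(1S,4R)-4-hydroxy-2-methyl-4-(propan-2-yl)cyclopent-2-en-1-yl]oxy}-5-methylcyclopent-2-en-1-one
Product: 10 crossed [2+2] photoadduct, a 2-oxabicyclo[2.1.1]hexane (O, C2, C1, C10, C6, with C5 as the second one-carbon bridge) fused to the cyclopentane C1–C5 and to the cyclopentanone C6–C10 (both C8 epimers)
Conditions: hν (medium-pressure Hg lamp, Pyrex filter, λ > 290 nm), degassed MeCN (5 mM), 15 °C
Reagents that add atoms: none
Why: Excitation of the 3-alkoxy enone and intersystem crossing give the triplet, whose α-carbon C10 should bond to C1 of the tethered alkene in a 1,5-closure that forms the oxolane ring O–C2–C1–C10–C6 and leaves a 1,4-biradical (α-oxy radical at C6, secondary radical at C5), which after spin inversion closes C5–C6 to complete the cyclobutane C1–C5–C6–C10. The closest known reaction type is the intramolecular crossed [2+2] photocycloaddition of 3-(alk-2-enyloxy)cycloalk-2-enones to 2-oxabicyclo[2.1.1]hexanes. Ring closures: the five-membered oxolane by the 5-exo-type 1,5-radical closure, and the four-membered ring by recombination of the 1,4-biradical. Stereocentres: C1 is set by the two-atom O–C2 tether, which reaches only the alkene face syn to the C2 oxygen; C5 follows because the second bond must enter the same face (C6 cis to C10, H5 on the β face); C6 and C10 are fixed by the cis geometry of the former enone double bond inside the cage. The step needs crossed and not straight regiochemistry, which the two-atom tether secures because the straight mode would require a first closure to a four- or six-membered ring, and it needs selective excitation, which holds because the enol ether enone is the only chromophore above 290 nm. The C8 methyl centre and the free C4 hydroxyl are remote from the reacting carbons and should be carried unchanged.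

Step 8
Reactants: 10 crossed [2+2] photoadduct
Product: 11 2α,4β-dihydroxy-5β-H-daucane-6,9-dione (cis-fused; both C8 epimers)
Conditions: 1 M aq. HCl, THF, 0 °C to rt
Reagents that add atoms: water, O
Why: De Mayo-type retro-aldol fragmentation, in which protonation of the C9 carbonyl lets the ether oxygen expel the strained C6–C10 bond and water converts the resulting C6 oxocarbenium ion into the C6 ketone with release of C2–OH; C1, C2, C4 and C5 are not involved, so the ring fusion should still be cis.

Step 9
Reactants: 11 2α,4β-dihydroxy-5β-H-daucane-6,9-dione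
Product: 12 2α-acetoxy-4β-hydroxy-5β-H-daucane-6,9-dione (cis-fused; both C8 epimers)
Conditions: Ac2O, pyridine, DMAP (5 mol%), CH2Cl2, 0 °C
Reagents that add atoms: acetic anhydride, CC(=O)OC(C)=O
Why: DMAP-catalysed acylation should take only the secondary C2 hydroxyl, because the hindered tertiary C4 hydroxyl does not react at 0 °C; this fixes the acetate before the second secondary hydroxyl (C6) exists.

Step 10
Reactants: 12 2α-acetoxy-4β-hydroxy-5β-H-daucane-6,9-dione
Product: 13 2α-acetoxy-4β-hydroxy-5α-H-daucane-6,9-dione (trans-fused; both C8 epimers)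
Conditions: DBU, toluene, 60 °C
Reagents that add atoms: none
Why: Thermodynamic epimerisation through the C5=C6 enolate should favour the trans ring fusion, which moves C6 away from the cis isopropyl group on C4 and allows a hydrogen bond from C4–OH to the C6 carbonyl; an amidine base in an aprotic solvent enolises the ketone without forming the C4 alkoxide that a retro-aldol would need.

Step 11
Reactants: 13 2α-acetoxy-4β-hydroxy-5α-H-daucane-6,9-dione
Product: 14 2α-acetoxy-4β,6α-dihydroxy-5α-H-daucan-9-one (both C8 epimers)
Conditions: Me4NBH(OAc)3, MeCN/AcOH (1:1), −20 °C to rt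
Reagents that add atoms: none
Why: Evans–Saksena reduction, in which the borohydride bound to C4–OH delivers hydride to the C6 carbonyl from the side of C4, which should give the 1,3-anti diol with the C6 oxygen on the α face, while the C9 ketone, which has no free hydroxyl within reach, is not reduced by this mild reagent.

Step 12
Reactants: 15 4-hydroxybenzoic acid
Product: 17 4-(tert-butyldimethylsilyloxy)benzoic acid, via bis-silylated 4-hydroxybenzoic acid 16 (not isolated)
Conditions: TBSCl (2.4 equiv), imidazole, DMF, rt; then AcOH/THF/H2O, rt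
Reagents that add atoms: tert-butyldimethylsilyl chloride, CC(C)(C)[Si](C)(C)Cl
Why: Exhaustive silylation followed by selective hydrolysis of the far more labile silyl ester should leave the aryl silyl ether in place.

Step 13
Reactants: 14 2α-acetoxy-4β,6α-dihydroxy-5α-H-daucan-9-one; 17 4-(tert-butyldimethylsilyloxy)benzoic acid
Product: 18 2α-acetoxy-6α-[4-(tert-butyldimethylsilyloxy)benzoyloxy]-4β-hydroxydaucan-9-one (both C8 epimers)
Conditions: EDC·HCl, DMAP, CH2Cl2, rt
Reagents that add atoms: none
Why: Steglich esterification should acylate the secondary C6 hydroxyl with retention, because the tertiary C4 hydroxyl is too hindered to compete.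

Step 14
Reactants: 18 2α-acetoxy-6α-[4-(tert-butyldimethylsilyloxy)benzoyloxy]-4β-hydroxydaucan-9-one
Product: 19 2α-acetoxy-6α-[4-(tert-butyldimethylsilyloxy)benzoyloxy]-4β-(trimethylsilyloxy)daucan-9-one (both C8 epimers)
Conditions: TMSOTf, 2,6-lutidine, CH2Cl2, −78 °C
Reagents that add atoms: trimethylsilyl trifluoromethanesulfonate, C[Si](C)(C)OS(=O)(=O)C(F)(F)F
Why: A silyl triflate with a hindered pyridine should silylate even this hindered tertiary alcohol at −78 °C, where the ketone is not enol-silylated, and so shields C4–OH from triflic anhydride in step 15.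

Step 15
Reactants: 19 2α-acetoxy-6α-[4-(tert-butyldimethylsilyloxy)benzoyloxy]-4β-(trimethylsilyloxy)daucan-9-one
Product: 20 2α-acetoxy-6α-[4-(tert-butyldimethylsilyloxy)benzoyloxy]-4β-(trimethylsilyloxy)dauc-8-en-9-yl trifluoromethanesulfonate
Conditions: Tf2O, 2,6-di-tert-butyl-4-methylpyridine, CH2Cl2, 0 °C to rt
Reagents that add atoms: trifluoromethanesulfonic anhydride, O=S(=O)(OS(=O)(=O)C(F)(F)F)C(F)(F)F
Why: Vinyl triflate formation by O-triflation of the ketone and E1-like proton loss should follow Zaitsev orientation and give the more substituted C8=C9 enol triflate from either C8 epimer, under conditions that leave the esters and silyl ethers intact.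

Step 16
Reactants: 20 2α-acetoxy-6α-[4-(tert-butyldimethylsilyloxy)benzoyloxy]-4β-(trimethylsilyloxy)dauc-8-en-9-yl trifluoromethanesulfonate
Product: 21 2α-acetoxy-6α-[4-(tert-butyldimethylsilyloxy)benzoyloxy]-4β-(trimethylsilyloxy)dauc-8-ene
Conditions: Pd(OAc)2 (5 mol%), PPh3 (10 mol%), HCO2H, Bu3N, DMF, 60 °C
Reagents that add atoms: none
Why: Palladium-catalysed formate reduction of the vinyl triflate (oxidative addition, formate exchange, decarboxylation, reductive elimination) should replace OTf by H with the double bond fixed at C8=C9; neither ester is allylic, so no π-allyl ionisation is possible.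

Step 17
Reactants: 21 2α-acetoxy-6α-[4-(tert-butyldimethylsilyloxy)benzoyloxy]-4β-(trimethylsilyloxy)dauc-8-ene
Product: 22 2α-acetoxy-4β-hydroxy-6α-(4-hydroxybenzoyloxy)dauc-8-ene (CNP0275279.1)
Conditions: TBAF, AcOH, THF, 0 °C
Reagents that add atoms: none
Why: Acetic acid-buffered fluoride should cleave the aryl silyl ether and the tertiary trimethylsilyl ether by Si–F bond formation without hydrolysing or migrating the acetate and the benzoate.

Compound list

1 | (R)-4-(tert-butyldimethylsilyloxy)cyclopent-2-en-1-one | CC(C)(C)[Si](C)(C)O[C@@H]1CC(=O)C=C1 | starting material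
2 | (3R,4R)-4-(tert-butyldimethylsilyloxy)-3-methyl-1-(trimethylsilyloxy)cyclopent-1-ene (methyl trans to OTBS) | C[Si](C)(C)OC1=C[C@@H](C)[C@H](O[Si](C)(C)C(C)(C)C)C1 | intermediate
3 | (R)-4-(tert-butyldimethylsilyloxy)-3-methylcyclopent-2-en-1-one | CC(C)(C)[Si](C)(C)O[C@@H]1CC(=O)C=C1C | intermediate
4 | isopropylmagnesium chloride | CC(C)[Mg]Cl | starting material
5 | (1R,4R)-4-(tert-butyldimethylsilyloxy)-3-methyl-1-(propan-2-yl)cyclopent-2-en-1-ol (OH cis to OTBS) | CC(C)(C)[Si](C)(C)O[C@@H]1C[C@@](O)(C(C)C)C=C1C | intermediate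
6 | (1R,4R)-3-methyl-1-(propan-2-yl)cyclopent-2-ene-1,4-diol (cis-diol) | O[C@@H]1C[C@@](O)(C(C)C)C=C1C | intermediate
7 | cyclopentane-1,3-dione | O=C1CCC(=O)C1 | starting material
8 | 3-{[(1S,4R)-4-hydroxy-2-methyl-4-(propan-2-yl)cyclopent-2-en-1-yl]oxy}cyclopent-2-en-1-one | O=C1C=C(O[C@H]2C[C@@](O)(C(C)C)C=C2C)CC1 | intermediate
9 | 3-{[(1S,4R)-4-hydroxy-2-methyl-4-(propan-2-yl)cyclopent-2-en-1-yl]oxy}-5-methylcyclopent-2-en-1-one (both C8 epimers) | O=C1C=C(O[C@H]2C[C@@](O)(C(C)C)C=C2C)CC1C | intermediate
10 | crossed [2+2] photoadduct: 2-oxabicyclo[2.1.1]hexane (O, C2, C1, C10, C6; C5 bridge) fused to the cyclopentane C1–C5 (1β-CH3, 4β-OH, 4α-iPr, 5β-H) and to the cyclopentanone C6–C10 (C9=O, 8-CH3, both C8 epimers) | O1[C@H]2C[C@@](O)(C(C)C)[C@H]3[C@@]14CC(C)C(=O)[C@@H]4[C@@]23C | intermediate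
11 | 2α,4β-dihydroxy-5β-H-daucane-6,9-dione (cis-fused; both C8 epimers) | O[C@H]1C[C@@](O)(C(C)C)[C@H]2C(=O)CC(C)C(=O)C[C@@]12C | intermediate
12 | 2α-acetoxy-4β-hydroxy-5β-H-daucane-6,9-dione (cis-fused; both C8 epimers) | CC(=O)O[C@H]1C[C@@](O)(C(C)C)[C@H]2C(=O)CC(C)C(=O)C[C@@]12C | intermediate
13 | 2α-acetoxy-4β-hydroxy-5α-H-daucane-6,9-dione (trans-fused; both C8 epimers) | CC(=O)O[C@H]1C[C@@](O)(C(C)C)[C@@H]2C(=O)CC(C)C(=O)C[C@@]12C | intermediate
14 | 2α-acetoxy-4β,6α-dihydroxy-5α-H-daucan-9-one (both C8 epimers) | CC(=O)O[C@H]1C[C@@](O)(C(C)C)[C@@H]2[C@@H](O)CC(C)C(=O)C[C@@]12C | intermediate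
15 | 4-hydroxybenzoic acid | O=C(O)c1ccc(O)cc1 | starting material
16 | tert-butyldimethylsilyl 4-(tert-butyldimethylsilyloxy)benzoate | CC(C)(C)[Si](C)(C)OC(=O)c1ccc(O[Si](C)(C)C(C)(C)C)cc1 | intermediate
17 | 4-(tert-butyldimethylsilyloxy)benzoic acid | O=C(O)c1ccc(O[Si](C)(C)C(C)(C)C)cc1 | intermediate
18 | 2α-acetoxy-6α-[4-(tert-butyldimethylsilyloxy)benzoyloxy]-4β-hydroxydaucan-9-one (both C8 epimers) | CC(=O)O[C@H]1C[C@@](O)(C(C)C)[C@@H]2[C@@H](OC(=O)c3ccc(O[Si](C)(C)C(C)(C)C)cc3)CC(C)C(=O)C[C@@]12C | intermediate
19 | 2α-acetoxy-6α-[4-(tert-butyldimethylsilyloxy)benzoyloxy]-4β-(trimethylsilyloxy)daucan-9-one (both C8 epimers) | CC(=O)O[C@H]1C[C@@](O[Si](C)(C)C)(C(C)C)[C@@H]2[C@@H](OC(=O)c3ccc(O[Si](C)(C)C(C)(C)C)cc3)CC(C)C(=O)C[C@@]12C | intermediate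
20 | 2α-acetoxy-6α-[4-(tert-butyldimethylsilyloxy)benzoyloxy]-4β-(trimethylsilyloxy)dauc-8-en-9-yl trifluoromethanesulfonate | CC(=O)O[C@H]1C[C@@](O[Si](C)(C)C)(C(C)C)[C@@H]2[C@@H](OC(=O)c3ccc(O[Si](C)(C)C(C)(C)C)cc3)CC(C)=C(OS(=O)(=O)C(F)(F)F)C[C@@]12C | intermediate
21 | 2α-acetoxy-6α-[4-(tert-butyldimethylsilyloxy)benzoyloxy]-4β-(trimethylsilyloxy)dauc-8-ene | CC(=O)O[C@H]1C[C@@](O[Si](C)(C)C)(C(C)C)[C@@H]2[C@@H](OC(=O)c3ccc(O[Si](C)(C)C(C)(C)C)cc3)CC(C)=CC[C@@]12C | intermediate
22 | 2α-acetoxy-4β-hydroxy-6α-(4-hydroxybenzoyloxy)dauc-8-ene (CNP0275279.1) | CC(=O)O[C@H]1C[C@@](O)(C(C)C)[C@@H]2[C@@H](OC(=O)c3ccc(O)cc3)CC(C)=CC[C@@]12C | target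

Total step count: 17. Longest linear sequence: 16 (steps 1–11 and 13–17, from 1 to 22); step 12 is a one-step side branch.

Steps most likely to fail

Step 7. The second bond must close at C5 next to C4, whose isopropyl group lies on the same face. The 1,4-biradical may therefore fall back to 9, and over the long irradiation this entails the α-methyl cyclopentanone of 10 may suffer Norrish type I cleavage of C8–C9. The fallback exchanges the order of methylation and irradiation and sets out from 8. Irradiation of 8 under the same filter should give the C8-unsubstituted crossed photoadduct F1, a single diastereomer whose unsubstituted cyclopentanone is less prone to α-cleavage. Methylation of F1 with LDA (2.2 equiv) and MeI should occur at C8, the only α-carbon that can be enolised, since C10 is a bridge carbon of the cage. The route is rejoined at 10.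

Step 10. Enolisation at the hindered C5–H may be slow, and under more forcing base the C4 alkoxide could start a retro-aldol cleavage of C4–C5 that scrambles C4. The fallback sets out from 12 and epimerises the protected aldol instead. Silylation (TMSOTf, 2,6-lutidine, −78 °C) gives the cis-fused 4β-trimethylsilyl ether F2. DBU should equilibrate it, with no alkoxide available, to the trans-fused 4β-trimethylsilyl ether F3. HF·pyridine then removes the silyl group, and the route is rejoined at 13.

Step 15. Proton loss from C10 instead of C8 would give the C9=C10 enol triflate, and triflic anhydride may attack the tertiary silyl ether. The fallback sets out from 18 and fixes the regiochemistry one stage earlier. Thermodynamic enol silylation (TMSCl, NaI, Et3N, MeCN), which also silylates C4–OH, should give the C8=C9 trimethylsilyl enol ether F4, which can be freed from any C9=C10 isomer. One equivalent of TBAT with N-(5-chloropyridin-2-yl)triflimide at −78 °C should then convert the enol ether regiospecifically into the triflate, and the route is rejoined at 20.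

Further compounds

F1 | step 7 | C8-unsubstituted crossed [2+2] photoadduct (2-oxabicyclo[2.1.1]hexane core, C9 ketone, 4β-OH) | O1[C@H]2C[C@@](O)(C(C)C)[C@H]3[C@@]14CCC(=O)[C@@H]4[C@@]23C
F2 | step 10 | 2α-acetoxy-4β-(trimethylsilyloxy)-5β-H-daucane-6,9-dione (cis-fused; both C8 epimers) | CC(=O)O[C@H]1C[C@@](O[Si](C)(C)C)(C(C)C)[C@H]2C(=O)CC(C)C(=O)C[C@@]12C
F3 | step 10 | 2α-acetoxy-4β-(trimethylsilyloxy)-5α-H-daucane-6,9-dione (trans-fused; both C8 epimers) | CC(=O)O[C@H]1C[C@@](O[Si](C)(C)C)(C(C)C)[C@@H]2C(=O)CC(C)C(=O)C[C@@]12C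
F4 | step 15 | 2α-acetoxy-6α-[4-(tert-butyldimethylsilyloxy)benzoyloxy]-4β,9-bis(trimethylsilyloxy)dauc-8-ene | CC(=O)O[C@H]1C[C@@](O[Si](C)(C)C)(C(C)C)[C@@H]2[C@@H](OC(=O)c3ccc(O[Si](C)(C)C(C)(C)C)cc3)CC(C)=C(O[Si](C)(C)C)C[C@@]12C
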